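**Plan**

1. Chain numbering: C1–C2 (CH2CH2 on the catechol ring), C3 (CH–OAc, R), C4, C5, C6=C7 (E, C7 on the 4-hydroxyphenyl ring). Retrosynthesis first removes the acetate and three silyl groups, then changes C3–O into C3–B(pin).
2. C4–C5 and C2–C3 are then cut in one event: a vinylboron ate complex (vinyl = C3=C4, phenethyl C1–C2 on boron) plus a 1-arylallyl–Pd electrophile (C5–C6–C7). Last come C2–B (styrene hydroboration), C1=C2 (Wittig) and C6–C7 (vinyl Grignard on an aldehyde).
3. Enabling feature: the O–C3H–C4H2–C5H2–C6=C7–aryl array, a carbinol carbon C3 whose neighbour C4 bears the allylic carbon of a cinnamyl group. C2 can arrive at C3 by 1,2-shift from boron, and the C3 oxygen can be the former boron.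
4. Forward: 3,4-dihydroxybenzaldehyde gives the phenethyl–B(pin) (3 steps); 4-hydroxybenzaldehyde gives a racemic 1-arylallyl acetate (2 steps); three-component union with vinyllithium; C–B to C–OH; acetylation; desilylation. The chain is joined as C1–C2, then C3=C4 on boron, then C4–C5 together with C2–C3; no ring is made.
5. Stereochemistry: C3 (R) comes from the chiral bisphosphine–Pd catalyst of the union (anti, stereospecific 1,2-shift) and is retained in the C–B oxidation. C6=C7 (E) comes from the syn-π-allyl complex, to which the racemic branched acetate converges.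

Key step: step 6

Remark: the stereocentre of the target as drawn is read as (R) (CIP order O > C2 branch > C4 branch > H). TIPS = triisopropylsilyl. Which antipode of the bisphosphine leads to (R) at C3 cannot be predicted with certainty and is to be settled in the first runs; both antipodes are commercial.

**Route**

Step 1
Reactants: 1 3,4-dihydroxybenzaldehyde
Product: 2 3,4-bis(triisopropylsilyloxy)benzaldehyde
Conditions: TIPSCl (2.5 equiv), imidazole (5 equiv), DMF, rt → 40 °C
Reagents that add atoms: triisopropylsilyl chloride, CC(C)[Si](Cl)(C(C)C)C(C)C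
Why: Imidazole-promoted O-silylation of both phenols; aryl TIPS ethers should survive the organolithium, perborate and acylation steps ahead and still fall to fluoride at the end.

Step 2
Reactants: 2 3,4-bis(triisopropylsilyloxy)benzaldehyde
Product: 3 4-ethenyl-1,2-bis(triisopropylsilyloxy)benzene
Conditions: Ph3PCH3Br, n-BuLi, THF, 0 °C; then 2, 0 °C → rt
Reagents that add atoms: methyltriphenylphosphonium bromide, C[P+](c1ccccc1)(c1ccccc1)c1ccccc1.[Br-]
Why: Wittig methylenation of a non-enolisable aryl aldehyde with the unstabilised ylide should give the styrene cleanly and supplies C2 of the chain.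

Step 3
Reactants: 3 4-ethenyl-1,2-bis(triisopropylsilyloxy)benzene
Product: 4 2-{2-[3,4-bis(triisopropylsilyloxy)phenyl]ethyl}-4,4,5,5-tetramethyl-1,3,2-dioxaborolane
Conditions: HBpin (1.2 equiv), [Ir(cod)Cl]2 (1.5 mol %), dppb (3 mol %), CH2Cl2, rt
Reagents that add atoms: pinacolborane, CC1(C)OBOC1(C)C
Why: Iridium-catalysed hydroboration of a vinylarene with pinacolborane is anti-Markovnikov, so boron should end on the terminal carbon (C2) and C1 becomes the benzylic CH2; no stereocentre is formed.

Step 4
Reactants: 5 4-hydroxybenzaldehyde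
Product: 6 4-(triisopropylsilyloxy)benzaldehyde
Conditions: TIPSCl (1.2 equiv), imidazole (2.5 equiv), DMF, rt
Reagents that add atoms: triisopropylsilyl chloride, CC(C)[Si](Cl)(C(C)C)C(C)C
Why: Imidazole-promoted O-silylation of the phenol, with the same silyl group as in 2 so that one fluoride treatment frees all three phenols at the end.

Step 5
Reactants: 6 4-(triisopropylsilyloxy)benzaldehyde
Product: 8 rac-1-[4-(triisopropylsilyloxy)phenyl]prop-2-en-1-yl acetate, via bromomagnesium alkoxide 7 (not isolated)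
Conditions: vinylMgBr (1.2 equiv), THF, −78 → 0 °C; then Ac2O (1.5 equiv), 0 °C → rt
Reagents that add atoms: vinylmagnesium bromide, C=C[Mg]Br; acetic anhydride, CC(=O)OC(C)=O
Why: Grignard 1,2-addition to the aryl aldehyde followed by O-acylation of the magnesium alkoxide in the same flask; the new carbinol centre is deliberately left racemic because Pd ionisation erases it in step 6.

Step 6
Reactants: 4 2-{2-[3,4-bis(triisopropylsilyloxy)phenyl]ethyl}-4,4,5,5-tetramethyl-1,3,2-dioxaborolane; 8 rac-1-[4-(triisopropylsilyloxy)phenyl]prop-2-en-1-yl acetate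
Product: 10 2-{(3R,6E)-1-[3,4-bis(triisopropylsilyloxy)phenyl]-7-[4-(triisopropylsilyloxy)phenyl]hept-6-en-3-yl}-4,4,5,5-tetramethyl-1,3,2-dioxaborolane, via lithium vinylborate complex 9 (not isolated)
Conditions: vinyl bromide, t-BuLi (2 equiv), Et2O, −78 °C; then 4, −78 → 0 °C; Et2O exchanged for THF; then 8, Pd2(dba)3 (2.5 mol %), H8-BINAP (6 mol %, its enantiomer chosen for the (3R) product, see Why), THF, 0 °C → rt
Reagents that add atoms: vinyllithium, [Li]C=C (made in the flask from vinyl bromide, C=CBr, and t-BuLi)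
Why: Proposed new method: vinyllithium adds to the vacant boron orbital of 4 to give ate complex 9, whose C3=C4 π-bond is made nucleophilic at C4 by the adjacent borate; Pd(0) ionises racemic 8 (or any linear isomer formed from it) to a single cationic syn-η3-(1-arylallyl)Pd–bisphosphine complex, C4 attacks its CH2 terminus on the face opposite to Pd, and in the same event the phenethyl group shifts from boron to C3 antiperiplanar to the forming C4–C5 bond, which gives the neutral secondary boronic ester and returns Pd(0). The closest known reaction types are the Pd-catalysed conjunctive cross-coupling of vinylboron ate complexes with aryl and alkenyl triflates and the allylation-triggered 1,2-boronate rearrangement of indolyl and substituted alkenyl boronates under Pd or Ir catalysis; what is new is the pairing of an unsubstituted vinylboronate with a linear-selective Pd-cinnamyl electrophile. No ring is closed. The one new stereocentre, C3, is controlled by the chiral bisphosphine on Pd: it selects which face of the vinyl group meets the allyl terminus, and because the 1,2-shift is stereospecifically anti this choice fixes C3; the ligand antipode that leads to the (R)-boronic ester is to be assigned in a first pair of runs by MTPA-ester analysis of 11. The step needs attack at the unsubstituted allyl terminus with E geometry, which the aryl group should secure by shielding the benzylic terminus and by sitting syn in the π-allyl, and it needs the rearrangement to outrun Suzuki-type transfer of vinyl or alkyl to Pd, which the coordinatively saturated bisphosphine π-allyl cation (no free site for transmetallation) and the presence of only one carbon ligand able to migrate should secure.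

Step 7
Reactants: 10 2-{(3R,6E)-1-[3,4-bis(triisopropylsilyloxy)phenyl]-7-[4-(triisopropylsilyloxy)phenyl]hept-6-en-3-yl}-4,4,5,5-tetramethyl-1,3,2-dioxaborolane
Product: 11 (3R,6E)-1-[3,4-bis(triisopropylsilyloxy)phenyl]-7-[4-(triisopropylsilyloxy)phenyl]hept-6-en-3-ol
Conditions: NaBO3·4H2O (5 equiv), THF/H2O 1:1, rt
Reagents that add atoms: sodium perborate (used as the tetrahydrate), [Na+].[Na+].O[B-]1(O)OO[B-](O)(O)OO1
Why: Peroxoborate oxidation of the C–B bond proceeds by 1,2-shift of C3 from boron to oxygen with retention, so the (R)-boronic ester should give the (R)-alcohol, and the weakly basic medium should spare the aryl silyl ethers and the styrene.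

Step 8
Reactants: 11 (3R,6E)-1-[3,4-bis(triisopropylsilyloxy)phenyl]-7-[4-(triisopropylsilyloxy)phenyl]hept-6-en-3-ol
Product: 12 (3R,6E)-1-[3,4-bis(triisopropylsilyloxy)phenyl]-7-[4-(triisopropylsilyloxy)phenyl]hept-6-en-3-yl acetate
Conditions: Ac2O, pyridine, DMAP (cat.), CH2Cl2, 0 °C → rt
Reagents that add atoms: acetic anhydride, CC(=O)OC(C)=O
Why: DMAP-catalysed O-acylation of the secondary alcohol; no bond to C3 is broken, so the configuration is kept.

Step 9
Reactants: 12 (3R,6E)-1-[3,4-bis(triisopropylsilyloxy)phenyl]-7-[4-(triisopropylsilyloxy)phenyl]hept-6-en-3-yl acetate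
Product: 13 (3R,6E)-1-(3,4-dihydroxyphenyl)-7-(4-hydroxyphenyl)hept-6-en-3-yl acetate
Conditions: TBAF (3.3 equiv), AcOH (3.5 equiv), THF, 0 °C → rt, under Ar
Reagents that add atoms: none
Why: Fluoride-mediated desilylation: fluoride attacks silicon of the three aryl silyl ethers (aryloxide leaving groups) much faster than anything reacts at the alkyl acetate, and the acetic acid buffer keeps the phenols protonated so that acyl transfer and catechol autoxidation should be avoided.

**Compound list**

1 | 3,4-dihydroxybenzaldehyde | O=Cc1ccc(O)c(O)c1 | starting material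
2 | 3,4-bis(triisopropylsilyloxy)benzaldehyde | O=Cc1ccc(O[Si](C(C)C)(C(C)C)C(C)C)c(O[Si](C(C)C)(C(C)C)C(C)C)c1 | intermediate
3 | 4-ethenyl-1,2-bis(triisopropylsilyloxy)benzene | C=Cc1ccc(O[Si](C(C)C)(C(C)C)C(C)C)c(O[Si](C(C)C)(C(C)C)C(C)C)c1 | intermediate
4 | 2-{2-[3,4-bis(triisopropylsilyloxy)phenyl]ethyl}-4,4,5,5-tetramethyl-1,3,2-dioxaborolane | CC1(C)OB(CCc2ccc(O[Si](C(C)C)(C(C)C)C(C)C)c(O[Si](C(C)C)(C(C)C)C(C)C)c2)OC1(C)C | intermediate
5 | 4-hydroxybenzaldehyde | O=Cc1ccc(O)cc1 | starting material
6 | 4-(triisopropylsilyloxy)benzaldehyde | O=Cc1ccc(O[Si](C(C)C)(C(C)C)C(C)C)cc1 | intermediate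
7 | bromomagnesium 1-[4-(triisopropylsilyloxy)phenyl]prop-2-en-1-olate (racemic, not isolated) | C=CC(O[Mg]Br)c1ccc(O[Si](C(C)C)(C(C)C)C(C)C)cc1 | intermediate
8 | rac-1-[4-(triisopropylsilyloxy)phenyl]prop-2-en-1-yl acetate | CC(=O)OC(C=C)c1ccc(O[Si](C(C)C)(C(C)C)C(C)C)cc1 | intermediate
9 | lithium {2-[3,4-bis(triisopropylsilyloxy)phenyl]ethyl}(ethenyl)(pinacolato)borate (not isolated) | [Li+].C=C[B-]1(CCc2ccc(O[Si](C(C)C)(C(C)C)C(C)C)c(O[Si](C(C)C)(C(C)C)C(C)C)c2)OC(C)(C)C(C)(C)O1 | intermediate
10 | 2-{(3R,6E)-1-[3,4-bis(triisopropylsilyloxy)phenyl]-7-[4-(triisopropylsilyloxy)phenyl]hept-6-en-3-yl}-4,4,5,5-tetramethyl-1,3,2-dioxaborolane | CC1(C)OB(OC1(C)C)[C@H](CC/C=C/c1ccc(O[Si](C(C)C)(C(C)C)C(C)C)cc1)CCc1ccc(O[Si](C(C)C)(C(C)C)C(C)C)c(O[Si](C(C)C)(C(C)C)C(C)C)c1 | intermediate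
11 | (3R,6E)-1-[3,4-bis(triisopropylsilyloxy)phenyl]-7-[4-(triisopropylsilyloxy)phenyl]hept-6-en-3-ol | O[C@H](CC/C=C/c1ccc(O[Si](C(C)C)(C(C)C)C(C)C)cc1)CCc1ccc(O[Si](C(C)C)(C(C)C)C(C)C)c(O[Si](C(C)C)(C(C)C)C(C)C)c1 | intermediate
12 | (3R,6E)-1-[3,4-bis(triisopropylsilyloxy)phenyl]-7-[4-(triisopropylsilyloxy)phenyl]hept-6-en-3-yl acetate | CC(=O)O[C@H](CC/C=C/c1ccc(O[Si](C(C)C)(C(C)C)C(C)C)cc1)CCc1ccc(O[Si](C(C)C)(C(C)C)C(C)C)c(O[Si](C(C)C)(C(C)C)C(C)C)c1 | intermediate
13 | (3R,6E)-1-(3,4-dihydroxyphenyl)-7-(4-hydroxyphenyl)hept-6-en-3-yl acetate | CC(=O)O[C@H](CC/C=C/c1ccc(O)cc1)CCc1ccc(O)c(O)c1 | target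

**Totals**

Total step count: 9. Longest linear sequence: 7 steps (steps 1, 2, 3, 6, 7, 8, 9).

**Steps most likely to fail**

Step 6 (Proposed new method). The ate complex may hand its vinyl or alkyl group to palladium (direct cross-coupling) faster than the 1,2-shift occurs, or the catalyst may discriminate the two faces of the vinyl group poorly. The fallback uses known chemistry: the C4–C5 bond is made by a sigmatropic shift and C3 is set by reagent-controlled lithiation–borylation. It sets out from 8 and returns at 10.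
- Ireland–Claisen rearrangement of 8 (LDA, TMSCl, THF, −78 °C → rt) should pass through trimethylsilyl ketene acetal F1 and a chair transition state with the aryl group equatorial. This gives trimethylsilyl (E)-5-[4-(triisopropylsilyloxy)phenyl]pent-4-enoate F2, which aqueous work-up hydrolyses to (E)-5-[4-(triisopropylsilyloxy)phenyl]pent-4-enoic acid F3.
- LiAlH4 (THF, 0 °C) should give (E)-5-[4-(triisopropylsilyloxy)phenyl]pent-4-en-1-ol F4, and N,N-diisopropylcarbamoyl chloride (Et3N, CH2Cl2, reflux) its N,N-diisopropylcarbamate F5.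
- Sparteine-mediated asymmetric deprotonation (s-BuLi, (−)-sparteine, Et2O, −78 °C) should give the (S)-α-lithiated carbamate F6. Boronic ester 4 should trap it with retention as boronate complex F7.
- MgBr2·OEt2 with warming should trigger the 1,2-shift of the phenethyl group with inversion at carbon and loss of the carbamate, which gives the (R)-boronic ester 10.

Step 9. Under the basicity of fluoride the acetate may be cleaved or may migrate to a phenoxide, and the liberated catechol may be oxidised by air. The fallback changes the protecting-group logic; it sets out from 11 and returns at 13.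
- Desilylation before any acetate is present (TBAF, AcOH, THF, 0 °C) should give (3R,6E)-1-(3,4-dihydroxyphenyl)-7-(4-hydroxyphenyl)hept-6-en-3-ol F8.
- Peracetylation (Ac2O, pyridine, DMAP) should give 4-[(3R,6E)-3-acetoxy-7-(4-acetoxyphenyl)hept-6-en-1-yl]-1,2-phenylene diacetate F9.
- Chemoselective cleavage of the three aryl acetates (NH4OAc, MeOH/H2O, rt), which are far better acyl donors than the secondary alkyl acetate, should then give 13.

Step 5. The electron-rich secondary benzylic allylic acetate may ionise, transpose or solvolyse during acylation or chromatography. The fallback builds a stable primary acetate with the alkene geometry fixed by olefination; it sets out from 6 and returns at 10.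
- Horner–Wadsworth–Emmons olefination (triethyl phosphonoacetate, NaH, THF, 0 °C) should give ethyl (E)-3-[4-(triisopropylsilyloxy)phenyl]prop-2-enoate F10.
- DIBAL-H (CH2Cl2, −78 °C) should give (E)-3-[4-(triisopropylsilyloxy)phenyl]prop-2-en-1-ol F11.
- Ac2O/pyridine should give (E)-3-[4-(triisopropylsilyloxy)phenyl]prop-2-en-1-yl acetate F12. It is used in step 6 in place of 8, should ionise to the same π-allyl complex, and gives 10.

**Further compounds**

F1 | step 6 | 1-[4-(triisopropylsilyloxy)phenyl]prop-2-en-1-yl 1-(trimethylsilyloxy)ethenyl ether (trimethylsilyl ketene acetal, racemic, not isolated) | C=C(O[Si](C)(C)C)OC(C=C)c1ccc(O[Si](C(C)C)(C(C)C)C(C)C)cc1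
F2 | step 6 | trimethylsilyl (E)-5-[4-(triisopropylsilyloxy)phenyl]pent-4-enoate | C[Si](C)(C)OC(=O)CC/C=C/c1ccc(O[Si](C(C)C)(C(C)C)C(C)C)cc1
F3 | step 6 | (E)-5-[4-(triisopropylsilyloxy)phenyl]pent-4-enoic acid | OC(=O)CC/C=C/c1ccc(O[Si](C(C)C)(C(C)C)C(C)C)cc1
F4 | step 6 | (E)-5-[4-(triisopropylsilyloxy)phenyl]pent-4-en-1-ol | OCCC/C=C/c1ccc(O[Si](C(C)C)(C(C)C)C(C)C)cc1
F5 | step 6 | (E)-5-[4-(triisopropylsilyloxy)phenyl]pent-4-en-1-yl N,N-diisopropylcarbamate | CC(C)N(C(C)C)C(=O)OCCC/C=C/c1ccc(O[Si](C(C)C)(C(C)C)C(C)C)cc1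
F6 | step 6 | (1S,4E)-1-lithio-5-[4-(triisopropylsilyloxy)phenyl]pent-4-en-1-yl N,N-diisopropylcarbamate ((−)-sparteine complex, not isolated) | CC(C)N(C(C)C)C(=O)O[C@@H]([Li])CC/C=C/c1ccc(O[Si](C(C)C)(C(C)C)C(C)C)cc1
F7 | step 6 | lithium {2-[3,4-bis(triisopropylsilyloxy)phenyl]ethyl}{(1S,4E)-1-(N,N-diisopropylcarbamoyloxy)-5-[4-(triisopropylsilyloxy)phenyl]pent-4-en-1-yl}(pinacolato)borate (not isolated) | [Li+].CC(C)N(C(C)C)C(=O)O[C@@H]([B-]1(CCc2ccc(O[Si](C(C)C)(C(C)C)C(C)C)c(O[Si](C(C)C)(C(C)C)C(C)C)c2)OC(C)(C)C(C)(C)O1)CC/C=C/c1ccc(O[Si](C(C)C)(C(C)C)C(C)C)cc1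
F8 | step 9 | (3R,6E)-1-(3,4-dihydroxyphenyl)-7-(4-hydroxyphenyl)hept-6-en-3-ol | O[C@H](CC/C=C/c1ccc(O)cc1)CCc1ccc(O)c(O)c1
F9 | step 9 | 4-[(3R,6E)-3-acetoxy-7-(4-acetoxyphenyl)hept-6-en-1-yl]-1,2-phenylene diacetate | CC(=O)O[C@H](CC/C=C/c1ccc(OC(C)=O)cc1)CCc1ccc(OC(C)=O)c(OC(C)=O)c1
F10 | step 5 | ethyl (E)-3-[4-(triisopropylsilyloxy)phenyl]prop-2-enoate | CCOC(=O)/C=C/c1ccc(O[Si](C(C)C)(C(C)C)C(C)C)cc1
F11 | step 5 | (E)-3-[4-(triisopropylsilyloxy)phenyl]prop-2-en-1-ol | OC/C=C/c1ccc(O[Si](C(C)C)(C(C)C)C(C)C)cc1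
F12 | step 5 | (E)-3-[4-(triisopropylsilyloxy)phenyl]prop-2-en-1-yl acetate | CC(=O)OC/C=C/c1ccc(O[Si](C(C)C)(C(C)C)C(C)C)cc1
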